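**Retrosynthetic overview**

1. Locants: ring C1 = C(OH)(CH2OAc), C2 and C3 = CH(OBz), C4=C5 = alkene, C6 = CH(OAc), C7 = the acetoxymethyl carbon. The four esters are placed last by reactivity, since the tertiary C1–OH is never acylated: 13 ⇐ triol diacetate 12 ⇐ tris-silyl diol 10 ⇐ hydroxy acid 8.
2. Key disconnection C1–C6. With C7 at the carboxyl level, C7(=O)–C1–C6–C5=C4 is a γ,δ-unsaturated acid (Claisen retron). Because C4 is also joined to C1 through C2–C3, the allyl vinyl ether C1=C7(O)–O–C4–C5=C6 folds into a six-membered lactone ring (O, C7, C1, C2, C3, C4) that carries the C5=C6 alkene on C4.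
3. Acid 8 therefore comes from 6-alkenyl δ-lactone 5 by a lactone-enolate (Ireland-type) Claisen ring contraction. C6–O is carried through as C6–B of an (E)-alkenyl boronate and unmasked with retention.
4. Lactone 5 ⇐ D-glucono-1,5-lactone: sugar C1 becomes C7, sugar C2–C6 become C1–C5 (C2 and C3 keep the glucose C3/C4 configuration), and only C6 is added, from Cl2CHBpin.
5. Ring order: the pyranone ring is bought with the starting material; the cyclohexene ring forms in the key step at the moment the pyranone opens. No other ring is made.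

Key step: step 4

Sugar locants are used for compounds 1–6 and for the Why lines of steps 1–4; the ring locants above are used from compound 7 onwards.

**Step 1**
Reactants: 1 D-glucono-1,5-lactone
Product: 2 2,3,4,6-tetra-O-triethylsilyl-D-glucono-1,5-lactone
Conditions: Et3SiCl, imidazole, DMF, 0 °C to rt
Reagents that add atoms: chlorotriethylsilane, CC[Si](Cl)(CC)CC
Why: Exhaustive O-silylation under amine base should cap all four hydroxyls while keeping the 1,5-lactone ring, as in the routine per-trimethylsilylation of this lactone; no stereocentre is touched.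

**Step 2**
Reactants: 2 2,3,4,6-tetra-O-triethylsilyl-D-glucono-1,5-lactone
Product: 3 2,3,4-tri-O-triethylsilyl-D-gluco-hexodialdono-1,5-lactone (the C6 aldehyde)
Conditions: (COCl)2, DMSO, CH2Cl2, −78 to −40 °C; then Et3N, −78 to 0 °C
Reagents that add atoms: none
Why: Under Swern conditions a primary triethylsilyl ether is exchanged for the alkoxysulfonium salt and oxidised directly to the aldehyde while secondary triethylsilyl ethers persist (oxidative desilylation), and the low temperature should protect C5 from epimerisation.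

**Step 3**
Reactants: 3 2,3,4-tri-O-triethylsilyl-D-gluco-hexodialdono-1,5-lactone; 4 2-(dichloromethyl)-4,4,5,5-tetramethyl-1,3,2-dioxaborolane
Product: 5 6,7-dideoxy-7-(4,4,5,5-tetramethyl-1,3,2-dioxaborolan-2-yl)-2,3,4-tri-O-triethylsilyl-D-gluco-hept-6-(E)-enono-1,5-lactone
Conditions: CrCl2, LiI, THF, rt
Reagents that add atoms: none
Why: The Takai–Utimoto olefination with a geminal dichromium boryl reagent should give the (E)-alkenyl boronate under non-basic conditions that tolerate the lactone, the silyl ethers and the epimerisable α-alkoxy aldehyde.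

**Step 4**
Reactants: 5 6,7-dideoxy-7-(pinacolatoboryl)-2,3,4-tri-O-triethylsilyl-D-gluco-hept-6-(E)-enono-1,5-lactone
Product: 8 (1R,2S,5R,6S)-2-hydroxy-1,5,6-tris(triethylsilyloxy)cyclohex-3-ene-1-carboxylic acid, via silyl ketene acetal 6 (not isolated), via trimethylsilyl ester allylboronate 7 (not isolated)
Conditions: TMSOTf, Et3N, PhMe, 0 °C to rt, then 90 °C; then NaBO3·4H2O, THF/H2O, rt
Reagents that add atoms: sodium perborate tetrahydrate (NaBO3·4H2O), [Na+].[O-]OB=O
Why: TMSOTf/Et3N should convert the lactone, without a free metal enolate, into the cyclic O-silyl ketene acetal 6, in which sugar atoms C2=C1(OSi)–O5–C5–C6=C7 form an allyl vinyl ether; on heating, a concerted [3,3]-sigmatropic shift forms C2–C7 (C1–C6 of the target) as the allylic C5–O5 bond breaks, which contracts the pyranone to the cyclohexene, creates the C4=C5 alkene and the carboxyl group, and leaves boron on C6. The closest known reaction type is the Claisen ring contraction of silyl ketene acetals of 6-alkenyl δ-lactones (lactone to cycloalkene carboxylic acid, dioxanone to dihydropyran), together with the known Claisen rearrangement of 3-boryl allyl esters to α-substituted allylboronates. The six-membered carbocycle closes across the 2,5-positions of the pyranone through a bicyclo[2.2.2]octane-like boat transition state, the only geometry the ring tether allows. The quaternary centre C1 is set by suprafacial delivery of the alkene to the ketene acetal face that carries the C5 side chain (transfer of the D-configuration of glucose C5, which itself becomes sp2), and C6 is set by the (E)-geometry of the alkenyl boronate, which in the enforced boat places boron cis to the carboxyl carbon; NaBO3 then replaces boron by hydroxyl with retention through a 1,2-boronate shift. The step needs O-silylation to outrun β-elimination of the C3 silyloxy group, which the enolate-free conditions and the poor leaving group should secure, and it needs no control at sugar C2, because that centre is planar in 6 and either C2 epimer would converge on the same product.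

**Step 5**
Reactants: 8 (1R,2S,5R,6S)-2-hydroxy-1,5,6-tris(triethylsilyloxy)cyclohex-3-ene-1-carboxylic acid
Product: 9 methyl (1R,2S,5R,6S)-2-hydroxy-1,5,6-tris(triethylsilyloxy)cyclohex-3-ene-1-carboxylate
Conditions: MeI, KHCO3, DMF, rt
Reagents that add atoms: iodomethane, CI
Why: SN2 O-alkylation of the carboxylate is insensitive to the hindered quaternary α-carbon, and the weak base should leave the free allylic hydroxyl and the silyl ethers untouched.

**Step 6**
Reactants: 9 methyl (1R,2S,5R,6S)-2-hydroxy-1,5,6-tris(triethylsilyloxy)cyclohex-3-ene-1-carboxylate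
Product: 10 [(1R,2S,5R,6S)-2-hydroxy-1,5,6-tris(triethylsilyloxy)cyclohex-3-en-1-yl]methanol
Conditions: i-Bu2AlH, CH2Cl2, −78 to 0 °C; aq KNaC4H4O6 work-up
Reagents that add atoms: none
Why: Hydride reduction of the α-alkoxy ester to the primary alcohol should proceed through cold aluminium alkoxides, which do not promote O-to-O silyl migration.

**Step 7**
Reactants: 10 [(1R,2S,5R,6S)-2-hydroxy-1,5,6-tris(triethylsilyloxy)cyclohex-3-en-1-yl]methanol
Product: 11 [(1R,2S,5R,6S)-2-acetoxy-1,5,6-tris(triethylsilyloxy)cyclohex-3-en-1-yl]methyl acetate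
Conditions: Ac2O, pyridine, DMAP (cat.), CH2Cl2, rt
Reagents that add atoms: acetic anhydride, CC(=O)OC(C)=O
Why: DMAP-catalysed acylation should esterify the only two free hydroxyls (primary C7–OH and secondary allylic C6–OH), the other three oxygens being silylated.

**Step 8**
Reactants: 11 [(1R,2S,5R,6S)-2-acetoxy-1,5,6-tris(triethylsilyloxy)cyclohex-3-en-1-yl]methyl acetate
Product: 12 [(1S,2S,5R,6S)-2-acetoxy-1,5,6-trihydroxycyclohex-3-en-1-yl]methyl acetate (same spatial arrangement as 11; the C1 descriptor changes only through CIP priorities)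
Conditions: HF·pyridine, pyridine, THF, 0 °C to rt
Reagents that add atoms: none
Why: Fluoride-driven desilylation under mildly acidic conditions should remove all three triethylsilyl groups, including the tertiary one, without hydrolysing or migrating the acetates.

**Step 9**
Reactants: 12 [(1S,2S,5R,6S)-2-acetoxy-1,5,6-trihydroxycyclohex-3-en-1-yl]methyl acetate
Product: 13 [(1R,2S,5R,6S)-2-acetoxy-5,6-bis(benzoyloxy)-1-hydroxycyclohex-3-en-1-yl]methyl acetate (CNP0196993.1)
Conditions: BzCl, pyridine, DMAP (cat.), CH2Cl2, 0 °C to rt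
Reagents that add atoms: benzoyl chloride, O=C(Cl)c1ccccc1
Why: Acylation should take the two secondary hydroxyls (C2, C3) and leave the hindered tertiary C1–OH free (steric differentiation of alcohols).

**Compound list**

1 | D-glucono-1,5-lactone | O=C1O[C@H](CO)[C@@H](O)[C@H](O)[C@H]1O | starting material
2 | 2,3,4,6-tetra-O-triethylsilyl-D-glucono-1,5-lactone, (3R,4S,5R,6R)-oxan-2-one | O=C1O[C@H](CO[Si](CC)(CC)CC)[C@@H](O[Si](CC)(CC)CC)[C@H](O[Si](CC)(CC)CC)[C@H]1O[Si](CC)(CC)CC | intermediate
3 | 2,3,4-tri-O-triethylsilyl-D-gluco-hexodialdono-1,5-lactone, (2S,3R,4S,5R)-6-oxo-3,4,5-tris(triethylsilyloxy)oxane-2-carbaldehyde | O=C1O[C@H](C=O)[C@@H](O[Si](CC)(CC)CC)[C@H](O[Si](CC)(CC)CC)[C@H]1O[Si](CC)(CC)CC | intermediate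
4 | 2-(dichloromethyl)-4,4,5,5-tetramethyl-1,3,2-dioxaborolane | ClC(Cl)B1OC(C)(C)C(C)(C)O1 | starting material
5 | (3R,4S,5R,6R)-6-[(E)-2-(4,4,5,5-tetramethyl-1,3,2-dioxaborolan-2-yl)ethenyl]-3,4,5-tris(triethylsilyloxy)oxan-2-one | O=C1O[C@H](/C=C/B2OC(C)(C)C(C)(C)O2)[C@@H](O[Si](CC)(CC)CC)[C@H](O[Si](CC)(CC)CC)[C@H]1O[Si](CC)(CC)CC | intermediate
6 | O-trimethylsilyl ketene acetal of 5 (C1=C2 double bond with OSiMe3 on C1 and OSiEt3 on C2; C3, C4, C5 as in 5) | C[Si](C)(C)OC1=C(O[Si](CC)(CC)CC)[C@@H](O[Si](CC)(CC)CC)[C@H](O[Si](CC)(CC)CC)[C@@H](/C=C/B2OC(C)(C)C(C)(C)O2)O1 | intermediate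
7 | trimethylsilyl (1R,2S,5R,6S)-2-(4,4,5,5-tetramethyl-1,3,2-dioxaborolan-2-yl)-1,5,6-tris(triethylsilyloxy)cyclohex-3-ene-1-carboxylate | C[Si](C)(C)OC(=O)[C@@]1(O[Si](CC)(CC)CC)[C@@H](B2OC(C)(C)C(C)(C)O2)C=C[C@@H](O[Si](CC)(CC)CC)[C@@H]1O[Si](CC)(CC)CC | intermediate
8 | (1R,2S,5R,6S)-2-hydroxy-1,5,6-tris(triethylsilyloxy)cyclohex-3-ene-1-carboxylic acid | OC(=O)[C@@]1(O[Si](CC)(CC)CC)[C@@H](O)C=C[C@@H](O[Si](CC)(CC)CC)[C@@H]1O[Si](CC)(CC)CC | intermediate
9 | methyl (1R,2S,5R,6S)-2-hydroxy-1,5,6-tris(triethylsilyloxy)cyclohex-3-ene-1-carboxylate | COC(=O)[C@@]1(O[Si](CC)(CC)CC)[C@@H](O)C=C[C@@H](O[Si](CC)(CC)CC)[C@@H]1O[Si](CC)(CC)CC | intermediate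
10 | [(1R,2S,5R,6S)-2-hydroxy-1,5,6-tris(triethylsilyloxy)cyclohex-3-en-1-yl]methanol | OC[C@@]1(O[Si](CC)(CC)CC)[C@@H](O)C=C[C@@H](O[Si](CC)(CC)CC)[C@@H]1O[Si](CC)(CC)CC | intermediate
11 | [(1R,2S,5R,6S)-2-acetoxy-1,5,6-tris(triethylsilyloxy)cyclohex-3-en-1-yl]methyl acetate | CC(=O)OC[C@@]1(O[Si](CC)(CC)CC)[C@@H](OC(C)=O)C=C[C@@H](O[Si](CC)(CC)CC)[C@@H]1O[Si](CC)(CC)CC | intermediate
12 | [(1S,2S,5R,6S)-2-acetoxy-1,5,6-trihydroxycyclohex-3-en-1-yl]methyl acetate | CC(=O)OC[C@@]1(O)[C@@H](OC(C)=O)C=C[C@@H](O)[C@@H]1O | intermediate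
13 | [(1R,2S,5R,6S)-2-acetoxy-5,6-bis(benzoyloxy)-1-hydroxycyclohex-3-en-1-yl]methyl acetate | CC(=O)OC[C@@]1(O)[C@@H](OC(C)=O)C=C[C@@H](OC(=O)c2ccccc2)[C@@H]1OC(=O)c1ccccc1 | target

**Step count and risks**

Total step count: 9. Longest linear sequence: 9 steps (1 to 13).

Steps most likely to fail:

Step 4. The C3 silyloxy group may be lost by β-elimination during enolisation, the crowded ketene acetal may decompose before it reaches the bridged boat transition state, or the allylic boronate may suffer protodeboronation. The fallback avoids any enolate and any allylboronate; it sets out from 5 and returns to the route at 10. i-Bu2AlH at −78 °C should reduce 5 to the lactol 6,7-dideoxy-7-(pinacolatoboryl)-2,3,4-tri-O-triethylsilyl-D-gluco-hept-6-(E)-enopyranose F1. Conversion into the glycosyl chloride ((COCl)2, DMF cat.) and DBU-induced 1,2-elimination should give the 2-silyloxy glycal F2. Copper-promoted etherification of the alkenyl boronate with 4-methoxybenzyl alcohol (Cu(OAc)2, Et3N, air; Chan–Lam type, with retention of alkene geometry) should give the (E)-enol ether glycal F3. Thermal Claisen rearrangement of this 6-alkenyl glycal (o-dichlorobenzene, about 200 °C; the known glycal-to-cyclohexenecarbaldehyde reaction) should pass through the same bridged boat and give the α-silyloxy aldehyde F4 with the 4-methoxybenzyloxy group cis to the formyl group. NaBH4 in MeOH should reduce it to the primary alcohol F5, and DDQ in wet CH2Cl2 should remove the 4-methoxybenzyl group to give 10.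

Step 2. The amine base may epimerise C5 through the aldehyde enol or eliminate the C4 silyloxy group, and discrimination between the primary and the secondary silyl ethers may be incomplete. The fallback separates deprotection from oxidation and uses no amine at the aldehyde stage; it sets out from 2 and returns at 3. Buffered HF·pyridine at 0 °C should cleave only the primary silyl ether to give the alcohol 2,3,4-tri-O-triethylsilyl-D-glucono-1,5-lactone F6, and Dess–Martin periodinane with NaHCO3 should oxidise it to 3.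

Step 3. The Lewis-acidic chromium salts may epimerise or reduce the α-alkoxy aldehyde, or the E/Z control may be insufficient for the key step. The fallback builds the alkenyl boronate by metathesis; it sets out from 3 and returns at 5. Methylenation that is selective for the aldehyde over the lactone (Zn, CH2Br2, TiCl4) should give the vinyl lactone 6,7-dideoxy-2,3,4-tri-O-triethylsilyl-D-gluco-hept-6-enono-1,5-lactone F7. Cross-metathesis with vinylboronic acid pinacol ester (second-generation Grubbs catalyst RuCl2(=CHPh)(PCy3)(H2IMes), CH2Cl2, 40 °C) should then give the (E)-alkenyl boronate 5 under thermodynamic control.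

**Further compounds**

F1 | step 4 | 6,7-dideoxy-7-(4,4,5,5-tetramethyl-1,3,2-dioxaborolan-2-yl)-2,3,4-tri-O-triethylsilyl-D-gluco-hept-6-(E)-enopyranose (anomeric mixture) | OC1O[C@H](/C=C/B2OC(C)(C)C(C)(C)O2)[C@@H](O[Si](CC)(CC)CC)[C@H](O[Si](CC)(CC)CC)[C@H]1O[Si](CC)(CC)CC
F2 | step 4 | 2-silyloxy glycal: 1,5-anhydro-6,7-dideoxy-7-(pinacolatoboryl)-2,3,4-tri-O-triethylsilyl-D-arabino-hepta-1,6-(E)-dienitol | C1=C(O[Si](CC)(CC)CC)[C@@H](O[Si](CC)(CC)CC)[C@H](O[Si](CC)(CC)CC)[C@@H](/C=C/B2OC(C)(C)C(C)(C)O2)O1
F3 | step 4 | (E)-enol ether glycal: as F2 with 4-methoxybenzyloxy in place of the boryl group | C1=C(O[Si](CC)(CC)CC)[C@@H](O[Si](CC)(CC)CC)[C@H](O[Si](CC)(CC)CC)[C@@H](/C=C/OCc2ccc(OC)cc2)O1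
F4 | step 4 | 2-(4-methoxybenzyloxy)-1,5,6-tris(triethylsilyloxy)cyclohex-3-ene-1-carbaldehyde, configured as 10 at all four centres | O=C[C@@]1(O[Si](CC)(CC)CC)[C@@H](OCc2ccc(OC)cc2)C=C[C@@H](O[Si](CC)(CC)CC)[C@@H]1O[Si](CC)(CC)CC
F5 | step 4 | [2-(4-methoxybenzyloxy)-1,5,6-tris(triethylsilyloxy)cyclohex-3-en-1-yl]methanol, configured as 10 | OC[C@@]1(O[Si](CC)(CC)CC)[C@@H](OCc2ccc(OC)cc2)C=C[C@@H](O[Si](CC)(CC)CC)[C@@H]1O[Si](CC)(CC)CC
F6 | step 2 | 2,3,4-tri-O-triethylsilyl-D-glucono-1,5-lactone | O=C1O[C@H](CO)[C@@H](O[Si](CC)(CC)CC)[C@H](O[Si](CC)(CC)CC)[C@H]1O[Si](CC)(CC)CC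
F7 | step 3 | 6,7-dideoxy-2,3,4-tri-O-triethylsilyl-D-gluco-hept-6-enono-1,5-lactone | O=C1O[C@H](C=C)[C@@H](O[Si](CC)(CC)CC)[C@H](O[Si](CC)(CC)CC)[C@H]1O[Si](CC)(CC)CC
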